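Its constants belong to no real substance; what happens was integrated by code.

We start from late times: what does this flask hold once the reserve of reagent in the second phase has been delivered, and how quickly does it get there?

    reagent in the reaction phase ⇌ reagent in the second phase, rate k1*([reagent in the reaction phase] - [reagent in the second phase]/K1) per volume of the first phase (K1 = 94.5, k1 = 1.63 × 10⁻⁴ /s)
    substrate + reagent in the reaction phase → target (k2 = 0.136 /M/s)
    reagent in the reaction phase + target → over-reacted product (k3 = 0.158 /M/s)

substrate 0.050 M; reagent in the second phase 0.0600 M; time 25 h; volume of the second phase over the first 0.50

- in the second phase: reagent in the second phase; everything else is in the first
- charges count per volume of the first phase; a concentration in a rate is the amount of a species over the volume of its own phase; every rate counts per litre of the first phase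
- run time (flask): 25 h

* the target standing at 25 h, as a percentage of the substrate charged
* the over-reacted product standing at 25 h, as a percentage of the substrate charged
* amount of target if the flask were left three thousand times as long, in percent of the substrate charged

This flask's charge offers 1.20 equivalents of reagent per substrate. Let a be the fraction of substrate left and s the selectivity factor, k3/k2, here 1.16. Both consuming steps take the same reagent, so the split follows a, whatever the pace of delivery: target = (a − a^s)/(s − 1). Reagent used is two for each substrate gone, less one for each target.

| substrate left | target | reagent used, equivalents |
|---|---|---|
| 75.0 % | 21.1 % | 0.289 |
| 66.7 % | 26.2 % | 0.405 |
| 25.0 % | 31.0 % | 1.19 |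

The last row uses about what was charged, so that row is our end state for this flask.

Now the pace. Reagent in the reaction phase has a half-life of 1.7 min by step 2 alone at the charged substrate, far shorter than the release time, partition ratio times volume ratio over transfer coefficient, 80.5 h. So crossing is the rate-limiting step, and the reserve decays exponentially with that time.

By 25 h we reckon this flask to have received 0.320 equivalents per substrate charged. This released amount is our dose. It lies about a quarter of the way from the first row to the second. Reading that far along the rows gives target 22.4 % and over-reacted product 4.79 %.

The forecast gives 22.3 %, 4.5 % and 30.9 %, each a little below ours, holding that the reagent “reacts far faster than it crosses over”.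

The simulation gives 22.3 %, 4.53 % and 30.9 %. At 25.0 h this flask still holds 73 % of its substrate. Substrate gone plus over-reacted product gives reagent used as 31.5 % of the substrate charged, against our dose of 32.0 %.

Take the neighbour charged with 0.013 M of substrate. Its dose at 25 h is 1.23, near the last row, so we expect that flask to stand close to this flask's end state. It holds substrate 27.9 %, target 32.2 % and over-reacted product 40.0 %.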